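One mM of impurity takes one mM of fresh carrier out of the round for good, so I counted these flasks in mM of carrier.

| setting | larch | oak | ash | birch |
|---|---|---|---|---|
| substrate | 0.80 M | 0.80 M | 0.80 M | 0.80 M |
| salt in the second phase | 1.20 equiv | 1.20 equiv | 1.20 equiv | 1.20 equiv |
| spent carrier | 15 mol% | 15 mol% | 15 mol% | 15 mol% |
| impurity | 30 mM | 100 mM | 300 mM | 800 mM |
| time | 30 h | 30 h | 30 h | 30 h |
| volume of the second phase over the first | 1.0 | 1.0 | 1.0 | 1.0 |

- amount of target at the end, in percent of the substrate charged for larch, oak, ash, birch, in this order
- the shape of the row from first to last (falls, then rises / rises, then falls / falls all the way / rises all the way / hardly changes)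

    fresh carrier + impurity → spent catalyst (k1 = 970 /M/h)
    substrate + fresh carrier → target + spent carrier (k2 = 9.3 /M/h)
    spent carrier + salt in the second phase ⇌ fresh carrier + spent salt in the second phase (K3 = 2.0, k3 = 24 /M/h)

I reckoned the run in slow motion. Substrate turns to target on fresh carrier, which leaves as spent carrier. Spent carrier meets the salt in the second phase and comes back fresh, leaving spent salt. Impurity turns fresh carrier into spent catalyst, with no way back. At the start the carrier, 120 mM, stood spent, and its forward half-life against the salt as charged was 1.8 min, so fresh carrier appeared within minutes.

The first question was therefore who meets fresh carrier first. I took the constant of the target step times c(substrate) as charged, over the constant of the impurity step, which gave 7.67 mM. This is the break-even impurity: the concentration at which impurity and substrate take fresh carrier equally fast, so that a flask gets this value over c(impurity) in target for each carrier lost. Larch's 30 mM stood above it, so I expected the impurity in larch to go first, leaving 90.0 mM of carrier, while oak would keep 20.0 mM.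

In the middle, those survivors turn over against the salt, whose excess over the substrate is 160 mM. I expected larch to finish, and oak, with less carrier, to slow late as the salt thinned and the exchange leaned back.

Ash holds more impurity than carrier, so I expected its end to come early, with 180 mM of impurity still there. Target in ash is then a small correction, and I computed just that. Each carrier lost yields the break-even impurity over c(impurity), and c(impurity) falls as carrier is lost, so the sum is the break-even impurity times the logarithm of charged over remaining impurity. That gave 3.92 mM in ash, or 0.490% of the substrate.

The forecast gave 99.7%, 89%, 0.49% and 0.16%, with the shape falls all the way. Its ground for ash and birch was that “the only target is the small share made before the carrier dies”.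

The simulation gave 99.9%, 89.3%, 0.489% and 0.156%, with the shape falls all the way.

Birch ended at 0.156% because of the step from fresh carrier and impurity to spent catalyst: the same flask without that step gives >99.9%. On birch, 7.67 mM times the logarithm of 800 mM over 680 mM gave 1.25 mM of target, or 0.156% of the substrate charged, and birch held 0.156% as target after 30.0 h.

The numbers are those of an exercise; the result is computed.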